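I began from a balance: I took each target made to have removed one substrate and one partner, so I reckoned with what was left rather than what was made, and partner, charged at 0.500 equiv, was the limiting reagent.

| setting | maple | cedar | north-west | west | south-west |
|---|---|---|---|---|---|
| substrate | 0.50 M | 0.75 M | 1.0 M | 1.0 M | 1.0 M |
| partner | 0.50 equiv | 0.50 equiv | 0.500 equiv | 0.500 equiv | 0.500 equiv |
| free catalyst | 5 mol% | 5 mol% | 5 mol% | 5 mol% | 5 mol% |
| added ligand | 220 mM | 220 mM | 220 mM | 220 mM | 220 mM |
| temperature | 15 °C | 50 °C | 80 °C | 50 °C | 20 °C |
| remark | run made earlier | run made earlier |  |  |  |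
| time |  |  | 20 h | 20 h | 20 h |

| run | time / h | target / % |
|---|---|---|
| maple | 50.0 | 13.2 |
| maple | 96.0 | 9.5 |
| maple | 144 | 6.9 |
| maple | 192 | 4.9 |
| maple | 240 | 3.7 |
| maple | 288 | 3.2 |
| cedar | 4.00 | 19.6 |
| cedar | 6.00 | 18.6 |
| cedar | 12.0 | 18.1 |
| cedar | 20.0 | 18.9 |
| cedar | 40.0 | 18.3 |
| cedar | 48.0 | 18.0 |

(standard deviation of a reading: 0.3 percentage points)

* the flask that comes out highest in amount of target, in percent of the substrate charged, or "all alike" when all lie within 1.5 percentage points (north-west / west / south-west / all alike)
* target at the end, in percent of the substrate charged, north-west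
* target at the end, in percent of the substrate charged, west
* target at the end, in percent of the substrate charged, south-west

I ran the readings in slow motion. In the first instants target climbed quickly when warm: in the cedar run it already read 19.6% at 4.00 h. The middle showed itself in the cold, where the maple run fell from 13.2% at 50.0 h to 3.2% at 288 h, with a half-life read as 101 h, so something was slowly taking target away. The end showed itself in cedar, which stayed flat from 12.0 h to 48.0 h. Its plateau of 18.3% gave 0.944 L mol⁻¹ for the plateau quotient, the concentration of target over the product of the concentrations of substrate left and partner left, each reckoned as charge minus target.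

West stood at cedar's temperature, so I solved the same quotient at the charges of west and got 21.3%. I reckoned nothing for the other two flasks.

The forecast named north-west as highest, with 37% there, 19.5% in west, which is lower than my figure, and 14% in south-west. Its grounds were that target relaxes to “a temperature-dependent equilibrium that favours it more when hot”.

The flasks gave 38.4% in north-west, the highest, 19.1% in west and 18.0% in south-west, so the forecast stood.

    substrate + partner ⇌ target (K = 2.50 L mol⁻¹, k = 0.960 L mol⁻¹ h⁻¹, Ea = 57.0 kJ mol⁻¹, ΔH = 18.0 kJ mol⁻¹)
    substrate + partner ⇌ isomer of the product (K = 76.0 L mol⁻¹, k = 0.0610 L mol⁻¹ h⁻¹, Ea = 81.0 kJ mol⁻¹, ΔH = −66.0 kJ mol⁻¹)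
    target + free catalyst ⇌ isomer of the product + free catalyst, rate k3*[free catalyst]*[target] forward; the back reaction follows from the equilibrium constant (k = 1.20 L mol⁻¹ h⁻¹, Ea = 81.0 kJ mol⁻¹)
    free catalyst + added ligand ⇌ idle complex (K = 3.40 L mol⁻¹, k = 0.480 L mol⁻¹ h⁻¹, Ea = 58.0 kJ mol⁻¹, ΔH = −4.00 kJ mol⁻¹)
    substrate + free catalyst → spent catalyst (k = 0.190 L mol⁻¹ h⁻¹, Ea = 72.0 kJ mol⁻¹)
    (constants at 20 °C)

Of the gap of 20 percentage points between north-west and south-west, the largest single effect, though not the whole of it, is what the temperature does to the turning of substrate and partner into target: without it the same two flasks differ by 7.5 points. In west, isomer of the product held 23.6%, which my subtraction had counted as left, so the amounts truly left give a quotient of 4.96 L mol⁻¹, not 0.944 L mol⁻¹. For the neighbour, west with 1.20 equiv of partner, 0.944 L mol⁻¹ gives 42.3%; the flask gives 34.9%, and its amounts left give a quotient of 4.96 L mol⁻¹.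

Readings and results are simulated from invented constants.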